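**Remark on the chemistry (assumption):** alkene 13 is drawn E; an E/Z mixture is expected and is acceptable, because step 8 removes the double bond.

**Check of the structures:** a three-carbon arm on ring A plus a nine-carbon arm on ring B give the twelve-carbon bridge, and 3 ring A atoms + O + 4 ring B atoms + 12 CH2 give 20 ring members. Precursor 11 and product 13 are therefore consistent with the target, and no structure needed correction. The precursor design is improved in one respect: the chain hydroxyl is unmasked before any aldehyde exists, and the second aldehyde is made by oxidation directly before the ring closure.

## Structural features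

The target (C24H32O4) has two benzene rings and no stereocentre, so no stereocentres stand next to each other and no configuration has to be set. Ring A is 1,3,5-trisubstituted: a free hydroxyl, the bridging ether oxygen and one end of the carbon chain are all meta to one another. Ring B carries the ether oxygen on C1, hydroxyls on both ortho carbons (C2 and C6) and the other chain end on C4, para to the ether oxygen. The rings are joined twice, by the diaryl ether oxygen and by an unbranched saturated twelve-carbon chain, which closes a 20-membered ring. The fragile groups are the three phenols, above all the electron-rich 2-aryloxyresorcinol unit of ring B, which oxidises easily; they are best kept as ethers until the last step. The real difficulties are the closure of the large ring against oligomerisation and the formation of a diaryl ether at an oxygen flanked by two ortho substituents. The key step exploits the featureless C12 bridge: any of its C–C bonds can be the closure site, and C9–C10 (C1 on ring B) leaves a three-carbon aldehyde arm on ring A and a nine-carbon aldehyde arm on ring B. The alkene that the closure leaves is erased by hydrogenation.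

## Logic of the disconnections

**16 from 14 (through 15).** The three O–CH3 bonds that 14 has in place of the O–H bonds of 16 are cut. The cut is made there because both aromatic building blocks are sold with exactly these methyl ethers, and methyl ethers are inert to every reagent of the route, low-valent titanium included. The gain is that no protecting group has to be put on or exchanged on either ring. The forward step must remove three methyl groups, two of them next to the hindered ether oxygen, without cleaving the aryl–O–aryl bond.

**14 from 13.** The C9–C10 single bond of the bridge is replaced by a double bond; no skeletal bond is cut. An alkene at that place is what a carbonyl coupling leaves behind. Nothing is gained in simplicity, but the geometry of 13 becomes irrelevant. The forward step only has to saturate a disubstituted alkene in a molecule that has no benzyl or halogen group.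

**13 from 11.** The C9=C10 double bond is cut into two aldehyde carbons. In a uniform chain the closure site can be chosen for the convenience of the arms: C1–C9 stay on ring B and C10–C12 on ring A. The gain is the largest of the route: the 20-membered ring is opened to an acyclic diaryl ether with two like functional groups that need not be told apart. The forward step must couple the two carbonyls within one molecule, and 11 must carry nothing else that low-valent titanium reduces.

**11 from 10, and 10 from 8 and 9.** The aldehyde at C9 is taken back to the primary alcohol of 10; then the bond between ring A and C12 is cut, which gives 8 and 9. A three-carbon aldehyde arm is what an aryl bromide and 9 deliver in one palladium-catalysed step, and ending with an oxidation means that 11 is made just before it is used. The gain is that one arm shrinks to a halogen on ring A. The forward steps need arylation at the terminal carbon of 9 with β-hydride elimination toward the carbinol carbon, tolerance of the free hydroxyl of 8, and an oxidation of 10 that leaves the existing aldehyde alone.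

**8 from 7.** The O–H bond at the chain terminus is traced back to an O–Si bond. The hydroxyl has to be masked during hydroboration and copper-catalysed etherification, and the mask comes off before any aldehyde is present. This is protecting-group bookkeeping without gain in simplicity. The forward step must be neutral to aryl ethers and to the aryl bromide.

**7 from 5 and 6.** The bond between the ether oxygen and ring A is cut. The oxygen belongs to ring B as a phenol between two methoxy groups, and ring A can carry two different halogens, one to be replaced by oxygen and one kept for the later C–C bond. The gain is the separation of the two arenes; 6 is commercial. The forward step must arylate a di-ortho-substituted phenol, at C–I and not at C–Br, and only once.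

**5 from 3 and 4; 4 from 2; 2 from 1.** The bond between C4 of ring B and C1 of the bridge is cut, which leads to 3 and 4; 4 is the hydroboration product of 2, and 2 is the silyl ether of 1. An sp2–sp3 coupling attaches the complete nine-carbon arm, with its terminal oxygen, at the only halogen of 3. The gain is that everything now rests on the commercial compounds 1, 3, 6 and 9. The forward steps need anti-Markovnikov hydroboration and a cross-coupling into an electron-rich aryl bromide that bears a free phenol, with alkyl transfer faster than β-hydride elimination.

## Other disconnections considered

**Alternative 1:** The cut runs through both arenes. In each ring the bond between the ester-bearing carbon and the chain-bearing carbon is broken, so that both benzene rings become the ends of one linear, two-directional polyketide-type chain, the bis(diketo-dioxinone) A1. In the forward step, heating A1 would release an acylketene at each end, the alcohol that becomes the ester group would trap it as a 3,5,7-triketo ester, and base followed by acid would close and aromatise both rings by intramolecular aldol condensation to the bis-resorcylate A2.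
- In its favour: both rings arise in one operation from acyclic material; the oxygen pattern and the chain position are fixed by the folding; no protecting group and no transition metal are needed; the twofold symmetry halves the number of distinct operations. On these points it is the equal or the better of the chosen plan.
- Against it here: A2 contains neither the diaryl ether, nor the third oxygen of ring B, nor the macrocycle, and its symmetry becomes a handicap because the target is unsymmetrical. Both ester groups would have to be removed, and one resorcinol oxygen would have to be joined to the carbon between the two hydroxyls of the other ring by oxidative phenol coupling. That coupling would have to prefer C–O over C–C bond formation, one position among several, and ring closure over oligomerisation, on two unprotected and easily over-oxidised rings.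
- Comparison: structurally it builds what can be bought (the oxygenated arenes) and leaves open what is hard (ether and ring). Mechanistically its key step is sound, but the step after it is the weak one. In step count, A1 itself needs a series of acylations, so the total would not be expected to fall below nine.

**Alternative 2:** The cut removes three C–C bonds of ring A, so that ring A comes from the four carbons of a 3-alkylcyclobutenone and the two carbons of an ethynyl ether on the ring B oxygen; in precursor A3 the C12 chain links these two ends. In the forward step, heating A3 in a hydrocarbon solvent would open the cyclobutenone to a vinylketene, which would add the electron-rich alkyne in a [2+2] cycloaddition. A second four-electron ring opening, a six-electron closure and tautomerisation would then give the phenol A4, closing ring A and the macrocycle together.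
- In its favour: the 1,3,5-pattern of ring A follows from the polarity of ketene and ynol ether; the hindered diaryl ether is never made by coupling, because the ring B oxygen is carried in and ring A grows on it; no metal is needed; A4 has the ring A hydroxyl free, so one demethylation remains after the key step, against two steps in the chosen plan. On the ether bond and on the endgame it is the better.
- Against it here: A3 combines a base- and nucleophile-sensitive cyclobutenone with an acid-sensitive aryl ethynyl ether of a di-ortho-substituted phenol, two ends that are laborious to install in one molecule. The cycloaddition is normally run bimolecularly and concentrated; here it would have to find a 20-membered transition state at high dilution, against ketene dimerisation and thermal loss of the ynol ether.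
- Comparison: structurally it forms more bonds and two rings in one step. Mechanistically the pericyclic cascade is well understood, but large-ring closure by it has less support than closure by carbonyl coupling. In step count it is shorter after the key step and longer before it, so no clear gain is expected.

**Alternative 3:** The cut is the bond from the ether oxygen to ring A, made at the oxidation level of a cyclohexenone: ring A is represented by a 5-alkyl-3-chlorocyclohex-2-enone tethered through the C12 chain to the free ring B phenol in A5. In the forward step the phenoxide of A5, formed with a carbonate base at high dilution, would add to C3 of the chloroenone and expel chloride (vinylogous acyl substitution). This would give the macrocyclic 3-aryloxy-enone A6, racemic at the chain-bearing carbon. Dehydrogenation would then aromatise ring A to A4, erasing the stereocentre, and demethylation would finish.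
- In its favour: the hardest intermolecular bond of the chosen plan, the ether at the hindered oxygen, is made by a polar addition–elimination on a reactive electrophile, without copper and without any iodide/bromide selectivity. On this bond it is the better. The need for high dilution is the same in both plans (equal).
- Against it here: ring A, a purchased arene in the chosen plan, would have to be built as a cyclohexane-1,3-dione derivative on the end of the long chain. The chloroenone would have to be generated while the phenol is masked and then unmasked without self-condensation. The vinylogous ester A6 is hydrolytically labile, and the aromatisation is an extra oxidation on a molecule with an electron-rich ring B.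
- Comparison: structurally it closes the ring at the heteroatom instead of in the chain. Mechanistically it is simple and polar. In step count it needs two steps after the key step, as the chosen plan does, but clearly more before it.

Key step: step 7

## Route

Step 1
Reactants: 1 non-8-en-1-ol
Product: 2 tert-butyl(dimethyl)(non-8-en-1-yloxy)silane
Conditions: TBSCl, imidazole, CH2Cl2, 0 °C → rt
Reagents that add atoms: tert-butyl(chloro)dimethylsilane (TBSCl), CC(C)(C)[Si](C)(C)Cl
Why: Standard silylation of a primary alcohol. The silyl ether keeps the hydroxyl from consuming borane in step 2 and from acting as a competing oxygen nucleophile in step 3.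

Step 2
Reactants: 2 tert-butyl(dimethyl)(non-8-en-1-yloxy)silane; 3 4-bromo-2,6-dimethoxyphenol
Product: 5 4-{9-[tert-butyl(dimethyl)silyloxy]nonyl}-2,6-dimethoxyphenol, via B-alkyl-9-BBN adduct 4 (not isolated)
Conditions: 9-BBN (0.5 M in THF), 0 °C → rt; then 3, Pd(OAc)2 (cat.), SPhos, aq. K3PO4, THF, 65 °C
Reagents that add atoms: none
Why: Hydroboration with the bulky bicyclic borane places boron on the terminal carbon, and the B-alkyl Suzuki–Miyaura coupling then joins that primary carbon to the aryl bromide. The electron-rich biaryl phosphine should allow oxidative addition even with the phenoxide present, and reductive elimination should outrun β-hydride elimination.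

Step 3
Reactants: 5 4-{9-[tert-butyl(dimethyl)silyloxy]nonyl}-2,6-dimethoxyphenol; 6 1-bromo-3-iodo-5-methoxybenzene
Product: 7 tert-butyl({9-[4-(3-bromo-5-methoxyphenoxy)-3,5-dimethoxyphenyl]nonyl}oxy)dimethylsilane
Conditions: CuI (10 mol %), picolinic acid (20 mol %), K3PO4, DMSO, 80 °C, under argon; 6 in slight excess
Reagents that add atoms: none
Why: Ullmann-type diaryl ether synthesis; the copper picolinate system is suited to ortho,ortho'-disubstituted phenols. The C–I bond should react well ahead of the C–Br bond at this temperature, so the bromide is kept for step 5, and the excess of 6 suppresses a second arylation.

Step 4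
Reactants: 7 tert-butyl({9-[4-(3-bromo-5-methoxyphenoxy)-3,5-dimethoxyphenyl]nonyl}oxy)dimethylsilane
Product: 8 9-[4-(3-bromo-5-methoxyphenoxy)-3,5-dimethoxyphenyl]nonan-1-ol
Conditions: CSA (cat.), MeOH–CH2Cl2, rt
Reagents that add atoms: none
Why: Acid-catalysed methanolysis of a primary silyl ether; aryl ethers and the aryl bromide are inert. Doing this before step 5 means that the deprotection never meets an enolisable aldehyde.

Step 5
Reactants: 8 9-[4-(3-bromo-5-methoxyphenoxy)-3,5-dimethoxyphenyl]nonan-1-ol; 9 allyl alcohol (prop-2-en-1-ol)
Product: 10 3-{3-[4-(9-hydroxynonyl)-2,6-dimethoxyphenoxy]-5-methoxyphenyl}propanal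
Conditions: Pd(OAc)2 (5 mol %), Bu4NCl, NaHCO3, DMF, 80–90 °C
Reagents that add atoms: none
Why: Heck reaction with allyl alcohol under ligand-free phase-transfer conditions. The arylpalladium species adds its aryl group to the terminal alkene carbon, and β-hydride elimination toward the carbinol carbon followed by tautomerisation should give the saturated aldehyde directly; the remote hydroxyl does not interfere.

Step 6
Reactants: 10 3-{3-[4-(9-hydroxynonyl)-2,6-dimethoxyphenoxy]-5-methoxyphenyl}propanal
Product: 11 9-{4-[3-methoxy-5-(3-oxopropyl)phenoxy]-3,5-dimethoxyphenyl}nonanal
Conditions: Dess–Martin periodinane, CH2Cl2, 0 °C → rt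
Reagents that add atoms: none
Why: Dess–Martin oxidation of a primary alcohol stops at the aldehyde under near-neutral conditions and leaves the aldehyde already present untouched. Dialdehyde 11 is used directly in step 7.

Step 7
Reactants: 11 9-{4-[3-methoxy-5-(3-oxopropyl)phenoxy]-3,5-dimethoxyphenyl}nonanal
Product: 13 macrocyclic alkene trimethyl ether (1^5,3^2,3^6-trimethoxy-2-oxa-1(1,3),3(1,4)-dibenzenacyclopentadecaphan-12-ene; E drawn), via titanium-bound macrocyclic 1,2-diolate 12 (not isolated)
Conditions: TiCl3(DME)1.5, Zn–Cu, DME, reflux; 11 added by syringe pump over ca. 30 h (high dilution), then continued reflux
Reagents that add atoms: none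
Why: This is a McMurry coupling: low-valent titanium, made in the flask from TiCl3 and the Zn–Cu couple, transfers one electron to each aldehyde. The two titanium-bound ketyl radicals combine carbon to carbon and form the C9–C10 bond as diolate 12; this radical–radical combination of two tethered carbonyl carbons is the event that closes the 20-membered ring, with both joined atoms and the new bond inside the ring. At reflux the oxophilic titanium then removes both oxygens from 12 and leaves alkene 13. The closest known reaction type is the intramolecular McMurry coupling of dialdehydes to macrocyclic alkenes, which includes cyclophanes with diaryl ether units. No stereocentre is formed, and the alkene geometry needs no control because step 8 erases it. The only selectivity required is ring closure over intermolecular coupling; slow addition keeps the concentration of uncoupled carbonyl very low, and coupling on the titanium surface makes this reaction comparatively insensitive to ring size. Two carbons of the same polarity are joined, so the two chain ends need no differentiation. The aryl methyl ethers, the diaryl ether and the saturated chain are inert, and 11 no longer contains a halide or any other reducible group.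

Step 8
Reactants: 13 macrocyclic alkene trimethyl ether
Product: 14 saturated macrocycle trimethyl ether (1^5,3^2,3^6-trimethoxy-2-oxa-1(1,3),3(1,4)-dibenzenacyclopentadecaphane)
Conditions: H2 (1 atm), 10% Pd/C, EtOAc, rt
Reagents that add atoms: none
Why: Heterogeneous catalytic hydrogenation of a disubstituted alkene; both geometric isomers converge on the same product. The molecule has no benzyl ether or halide, and diaryl ethers are stable under these conditions.

Step 9
Reactants: 14 saturated macrocycle trimethyl ether
Product: 16 target triol (2-oxa-1(1,3),3(1,4)-dibenzenacyclopentadecaphane-1^5,3^2,3^6-triol), via tris(dibromoboryl) ether 15 (not isolated)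
Conditions: BBr3 (excess), CH2Cl2, −78 °C → rt; then H2O, 0 °C
Reagents that add atoms: none
Why: Lewis-acid cleavage of aryl methyl ethers: boron binds the methoxy oxygen and bromide attacks the methyl carbon. The diaryl ether offers no sp3 carbon for bromide and should survive, and water hydrolyses 15 to the free triol, which is worked up with exclusion of air.

## Compound list

1 | non-8-en-1-ol | OCCCCCCCC=C | starting material
2 | tert-butyl(dimethyl)(non-8-en-1-yloxy)silane | CC(C)(C)[Si](C)(C)OCCCCCCCC=C | intermediate
3 | 4-bromo-2,6-dimethoxyphenol | COc1cc(Br)cc(OC)c1O | starting material
4 | 9-{9-[tert-butyl(dimethyl)silyloxy]nonyl}-9-borabicyclo[3.3.1]nonane (formed in the flask, not isolated) | CC(C)(C)[Si](C)(C)OCCCCCCCCCB1C2CCCC1CCC2 | intermediate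
5 | 4-{9-[tert-butyl(dimethyl)silyloxy]nonyl}-2,6-dimethoxyphenol | COc1cc(CCCCCCCCCO[Si](C)(C)C(C)(C)C)cc(OC)c1O | intermediate
6 | 1-bromo-3-iodo-5-methoxybenzene | COc1cc(Br)cc(I)c1 | starting material
7 | tert-butyl({9-[4-(3-bromo-5-methoxyphenoxy)-3,5-dimethoxyphenyl]nonyl}oxy)dimethylsilane | COc1cc(Br)cc(Oc2c(OC)cc(CCCCCCCCCO[Si](C)(C)C(C)(C)C)cc2OC)c1 | intermediate
8 | 9-[4-(3-bromo-5-methoxyphenoxy)-3,5-dimethoxyphenyl]nonan-1-ol | COc1cc(Br)cc(Oc2c(OC)cc(CCCCCCCCCO)cc2OC)c1 | intermediate
9 | allyl alcohol (prop-2-en-1-ol) | OCC=C | starting material
10 | 3-{3-[4-(9-hydroxynonyl)-2,6-dimethoxyphenoxy]-5-methoxyphenyl}propanal | COc1cc(CCC=O)cc(Oc2c(OC)cc(CCCCCCCCCO)cc2OC)c1 | intermediate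
11 | 9-{4-[3-methoxy-5-(3-oxopropyl)phenoxy]-3,5-dimethoxyphenyl}nonanal | COc1cc(CCC=O)cc(Oc2c(OC)cc(CCCCCCCCC=O)cc2OC)c1 | intermediate
12 | titanium-bound macrocyclic 1,2-diolate at C9 and C10 of the bridge (mixture of diastereomers, further ligands on titanium not drawn; formed in the flask, not isolated) | COc1cc2cc(c1)Oc1c(OC)cc(cc1OC)CCCCCCCCC1O[Ti]OC1CC2 | intermediate
13 | macrocyclic alkene trimethyl ether: the 20-membered ring of 16 with all three hydroxyls as methyl ethers and a C9=C10 double bond in the bridge (C1 on ring B); E drawn, E/Z mixture carried on | COc1cc2cc(c1)Oc1c(OC)cc(cc1OC)CCCCCCCC/C=C/CC2 | intermediate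
14 | saturated macrocycle trimethyl ether: 16 with all three hydroxyls as methyl ethers | COc1cc2cc(c1)Oc1c(OC)cc(cc1OC)CCCCCCCCCCCC2 | intermediate
15 | tris(dibromoboryl) ether of 16 (each phenol oxygen bearing BBr2; formed in the flask, not isolated) | BrB(Br)Oc1cc2cc(c1)Oc1c(OB(Br)Br)cc(cc1OB(Br)Br)CCCCCCCCCCCC2 | intermediate
16 | target: 20-membered macrocyclic diaryl ether; ring A 5-hydroxy-1,3-phenylene, ring B 2,6-dihydroxy-1,4-phenylene with the ether oxygen on C1, bridged by dodecane-1,12-diyl; no stereocentre | Oc1cc2cc(c1)Oc1c(O)cc(cc1O)CCCCCCCCCCCC2 | target

## Step count and least certain steps

Total: 9 steps. Longest linear sequence: 9 steps (1 to 16); 3, 6 and 9 enter as purchased compounds.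

**Step 7 (key step).** The most likely failure is intermolecular coupling to dimers and oligomers, because closure of a 20-membered ring is entropically slow and any build-up of free dialdehyde favours chain growth. Two further risks are arrest at the diol stage if deoxygenation is incomplete, and simple reduction or aldol condensation of the unhindered aldehydes on the Lewis-acidic titanium surface. The fallback sets out from 11. Double Wittig methylenation (Ph3P=CH2, THF) would give the diene 2-[3-(but-3-en-1-yl)-5-methoxyphenoxy]-5-(dec-9-en-1-yl)-1,3-dimethoxybenzene F1. Ring-closing metathesis with the second-generation Grubbs catalyst in dilute CH2Cl2 would then expel ethene and form the same C9=C10 bond. The fallback returns to the route at 13 and costs one extra step.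

**Step 3.** The phenoxide of 5 is flanked by two methoxy groups, so coordination to copper and C–O bond formation may be slow. Prolonged heating invites loss of the iodide/bromide selectivity, a second arylation at the bromide of 7, protodeiodination of 6, and copper-mediated oxidation of the electron-rich phenoxide if air enters. The fallback sets out from 5 and 6. Oxidation of 6 (mCPBA, TsOH, MeCN) and capture by 1,3,5-trimethoxybenzene would give (3-bromo-5-methoxyphenyl)(2,4,6-trimethoxyphenyl)iodonium 4-methylbenzenesulfonate F2. Metal-free arylation of 5 with F2 (K2CO3 or t-BuOK, THF, rt) transfers the less electron-rich aryl group, tolerates di-ortho-substituted phenoxides and leaves the bromide alone. It returns to the route at 7.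

**Step 5.** Arylation may occur partly at the internal alkene carbon (branched aldehyde), β-hydride elimination may go away from the carbinol carbon (cinnamyl-type alcohol), and at the temperature an aryl bromide needs the ligand-free catalyst may precipitate as palladium black or the product aldehyde may undergo aldol condensation. The fallback sets out from 7 and replaces steps 4 to 6 by three other steps.
- Hydroboration of tert-butyl(dimethyl)(prop-2-en-1-yloxy)silane with 9-BBN would give 9-{3-[tert-butyl(dimethyl)silyloxy]propyl}-9-borabicyclo[3.3.1]nonane F3.
- B-alkyl Suzuki–Miyaura coupling of F3 with 7 (Pd(OAc)2, SPhos, aq. K3PO4, THF) would give the bis-silyl ether tert-butyl{3-[3-(4-{9-[tert-butyl(dimethyl)silyloxy]nonyl}-2,6-dimethoxyphenoxy)-5-methoxyphenyl]propoxy}dimethylsilane F4.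
- Acid-catalysed methanolysis would give the diol 9-{4-[3-(3-hydroxypropyl)-5-methoxyphenoxy]-3,5-dimethoxyphenyl}nonan-1-ol F5.
- Twofold Dess–Martin oxidation of F5 returns to the route at 11.

**Step 2.** Under the basic conditions 3 is a phenoxide, which makes the C–Br bond very electron-rich and oxidative addition slow. The alkylborane may then be lost by protodeboronation or by β-hydride elimination, and the phenoxide can bind boron. The fallback sets out from 3. Benzylation (BnBr, K2CO3, DMF) would give 2-(benzyloxy)-5-bromo-1,3-dimethoxybenzene F6. Coupling of F6 with 4 under the conditions of step 2 would give tert-butyl({9-[4-(benzyloxy)-3,5-dimethoxyphenyl]nonyl}oxy)dimethylsilane F7. Hydrogenolysis (H2, Pd/C, EtOAc) returns to the route at 5, at the cost of two extra steps.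

## Further compounds

F1 | step 7 | 2-[3-(but-3-en-1-yl)-5-methoxyphenoxy]-5-(dec-9-en-1-yl)-1,3-dimethoxybenzene | COc1cc(CCC=C)cc(Oc2c(OC)cc(CCCCCCCCC=C)cc2OC)c1
F2 | step 3 | (3-bromo-5-methoxyphenyl)(2,4,6-trimethoxyphenyl)iodonium 4-methylbenzenesulfonate | COc1cc(Br)cc([I+]c2c(OC)cc(OC)cc2OC)c1.Cc1ccc(cc1)S(=O)(=O)[O-]
F3 | step 5 | 9-{3-[tert-butyl(dimethyl)silyloxy]propyl}-9-borabicyclo[3.3.1]nonane | CC(C)(C)[Si](C)(C)OCCCB1C2CCCC1CCC2
F4 | step 5 | tert-butyl{3-[3-(4-{9-[tert-butyl(dimethyl)silyloxy]nonyl}-2,6-dimethoxyphenoxy)-5-methoxyphenyl]propoxy}dimethylsilane | COc1cc(CCCO[Si](C)(C)C(C)(C)C)cc(Oc2c(OC)cc(CCCCCCCCCO[Si](C)(C)C(C)(C)C)cc2OC)c1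
F5 | step 5 | 9-{4-[3-(3-hydroxypropyl)-5-methoxyphenoxy]-3,5-dimethoxyphenyl}nonan-1-ol | COc1cc(CCCO)cc(Oc2c(OC)cc(CCCCCCCCCO)cc2OC)c1
F6 | step 2 | 2-(benzyloxy)-5-bromo-1,3-dimethoxybenzene | COc1cc(Br)cc(OC)c1OCc1ccccc1
F7 | step 2 | tert-butyl({9-[4-(benzyloxy)-3,5-dimethoxyphenyl]nonyl}oxy)dimethylsilane | COc1cc(CCCCCCCCCO[Si](C)(C)C(C)(C)C)cc(OC)c1OCc1ccccc1
A1 | alternative 1 | 6,6'-(2,4,17,19-tetraoxoicosane-1,20-diyl)bis(2,2-dimethyl-4H-1,3-dioxin-4-one) | CC1(C)OC(CC(=O)CC(=O)CCCCCCCCCCCCC(=O)CC(=O)CC2=CC(=O)OC(C)(C)O2)=CC(=O)O1
A2 | alternative 1 | dimethyl 6,6'-(dodecane-1,12-diyl)bis(2,4-dihydroxybenzoate) | COC(=O)c1c(O)cc(O)cc1CCCCCCCCCCCCc1cc(O)cc(O)c1C(=O)OC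
A3 | alternative 2 | 3-{12-[4-(ethynyloxy)-3,5-dimethoxyphenyl]dodecyl}cyclobut-2-en-1-one | O=C1C=C(CCCCCCCCCCCCc2cc(OC)c(OC#C)c(OC)c2)C1
A4 | alternative 2 | macrocycle 16 with the two ring B hydroxyls as methyl ethers and the ring A hydroxyl free | COc1cc2cc(OC)c1Oc1cc(O)cc(c1)CCCCCCCCCCCC2
A5 | alternative 3 | 3-chloro-5-[12-(4-hydroxy-3,5-dimethoxyphenyl)dodecyl]cyclohex-2-en-1-one (racemic) | COc1cc(CCCCCCCCCCCCC2CC(Cl)=CC(=O)C2)cc(OC)c1O
A6 | alternative 3 | macrocyclic 3-aryloxycyclohex-2-en-1-one: ring B 2,6-dimethoxy-1,4-phenylene, ether oxygen on C3 of the enone, C12 bridge from C5 of the enone to ring B (racemic) | COc1cc2cc(OC)c1OC1=CC(=O)CC(C1)CCCCCCCCCCCC2
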